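Read the rates off the two simulated runs before anything else is attempted.

in all of them: substrate 0.30 M; free catalyst 1.5 mM
- Thursday's: partner 0.27 M; impurity 0.54 mM; run made earlier
- Sunday's: partner 0.27 M; impurity 1.2 mM; run made earlier
- flask: partner 0.270 M; impurity 0.80 mM

- Thursday's (time / h: product / %, substrate / %): 0.500: 8.0, 92.1; 0.833: 12.4, 86.6; 1.50: 23.9, 77.2; 3.00: 46.3, 54.0; 6.00: 61.9, 37.7
- Sunday's (time / h: product / %, substrate / %): 1.33: 7.1, 91.8; 2.50: 13.3, 87.9; 4.00: 18.8, 80.1; 5.00: 24.4, 75.6; 6.00: 30.3, 70.4

(each reading ± 0.5 percentage points)

* apparent order in free catalyst when 50% of the substrate are converted (percent change of the rate of making product for one percent more free catalyst charged)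
* factor on the rate of making product when 50% of the substrate are converted if free catalyst is charged twice over

- the numbers in the tables scatter by 0.5 percentage points (one standard deviation)
- no earlier run changes the charge of free catalyst; that part of a forecast is a guess

Thursday's product climbs steadily to 46.3% at 3.00 h, and Sunday's to 30.3% at 6.00 h. Dividing one mean rate by the other removes time and gives 3.06. The two runs differ in impurity, so a first estimate lets each impurity take one catalyst for good. That leaves 0.960 mM on Thursday and 0.300 mM on Sunday, a ratio of 3.20. The two ratios lie close, though not on top of each other, and the first comes from scattered readings, so the one-for-one loss is kept as an estimate.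

On this estimate the new flask works with 0.700 mM. Its figure is 2.14: the catalyst charged over the catalyst that the impurity leaves, here called the gearing. One percent more catalyst charged is a larger percentage of what survives, so the gearing is my estimate of the order. On the same estimate, doubling the charge gives a factor of 3.14.

The objection is that the question looks at 50% conversion, not at the steady stretch. Thursday gains 16 percentage points in its last 3.00 h, although one-for-one use would leave 0.0843 M of partner, the limiting reagent. No earlier run varies the catalyst, so this doubt is not computed away here, and the gearing stands with it.

The forecast gives 2.1 and 3.1, the same as my reckoning, on the ground that “the rate is roughly first order in the remaining catalyst”.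

The flask gives an order of 2.5, above the forecast, and a factor of 3.25, within the margin.

    substrate + free catalyst ⇌ catalyst intermediate A (K = 5.40 L mol⁻¹, k = 220 L mol⁻¹ min⁻¹)
    free catalyst + impurity → spent catalyst (k = 7200 L mol⁻¹ min⁻¹)
    partner + catalyst intermediate B → catalyst intermediate C (k = 1600 L mol⁻¹ min⁻¹)
    partner → decomposed reagent (k = 0.00290 min⁻¹)
    catalyst intermediate A ⇌ catalyst intermediate B (K = 2.00, k = 4.00 min⁻¹)
    catalyst intermediate C → free catalyst + product (k = 1.30 min⁻¹)

The flask's order of 2.5 stands above its gearing of 2.14. Take away the path from free catalyst and impurity to spent catalyst, and a second flask with the same charge has a gearing of one. Its order falls to 1.0, and its rate at 50% conversion is 2.21 times that of the actual flask, against a gearing of 2.14 in the actual flask.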